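## The problem

The target 21 is a phenylcoumaran neolignan. It is a 2,3-dihydrobenzofuran whose benzene ring (ring B) carries a methoxy group at C7 and a 3-(sulfooxy)propyl chain at C5; C2 bears a 4-hydroxy-3-methoxyphenyl group (ring A) and C3 bears a hydroxymethyl group (its carbon is called C9 here). The two adjacent stereocentres are 2S and 3R, with aryl and hydroxymethyl trans. They are unequal as control elements. C3 is a plain benzylic C–H centre that cannot be corrected once set. C2 is para-benzylic to the free ring A phenol and can open and reclose through a quinone methide, so C3 can dictate C2 but not the reverse. Three hydroxyl functions of different kind must be told apart: the phenol, the C9 alcohol and the chain alcohol that carries the sulfate. The sulfate monoester is polar and acid-labile and belongs late in the route. The benzylic aryl ether O1–C2 is the most fragile skeletal bond, open to hydrogenolysis and, with the para-phenol free, to ring opening. The feature that invites a late ring closure is that C2 is the para-benzylic carbon of a 4-alkyl-2-methoxyphenol (ring A), the substrate motif of flavin-dependent 4-alkylphenol oxidases, while O1 is the ring B phenol oxygen held five atoms away (O1–C7a–C3a–C3–C2).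

## Retrosynthesis

**21 to 19 (O1–C2).** The last bond made is O1–C2. Cutting it opens the dihydrofuran and removes the C2 stereocentre, leaving the acyclic diarylpropanol 19 with one stereocentre and every heteroatom of the target in place. The neighbouring cuts (C3–C3a or C2–C3) would put a ring-forming C–C bond construction late and would force all deprotection, hydrogenolysis included, onto the finished benzylic ether. The forward step must remove one hydrogen from the ring A benzylic CH2 and one from the ring B phenol. A flavin-dependent 4-alkylphenol oxidase is asked to turn ring A into para-quinone methide 20, which the ring B phenol captures. Two demands follow: ring A must be oxidised and not ring B, and C3 must steer C2 to trans. The first is the weak point, and it is strengthened within the same disconnection by oxidising the sulfate itself rather than a protected relative. Ring B then differs from ring A by two ortho substituents and by an anionic chain, and the substrate dissolves in buffer. The second demand rests on the reversibility of the closure through 20.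

**19 to 15 (S–O and three O–benzyl bonds).** Cutting the sulfate S–O bond and three O–CH2Ph bonds leads back through 18, 17 and 16 to alcohol 15. Sulfating after ring closure would require distinguishing three hydroxyls on a fragile product. Debenzylating after ring closure would expose O1–C2 to hydrogenolysis. In 18 there is no benzylic C–O bond other than those of the protecting groups, so one hydrogenolysis can remove all three. The forward sequence asks only for orthogonality between one silyl ether (chain oxygen) and benzyl ethers (both phenols and C9–OH).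

**15 to 10 and 12 (C2–C3).** The bond between the stereogenic carbon and the ring A benzylic CH2 is cut, giving imide 10 (through 14 and enolate 13) and bromide 12. The alternatives at this carbon are weaker: arylation at C3–C3a has no reliable auxiliary-controlled version, and hydroxymethylation at C3–C9 would start from a 1,2-diarylethane without an activating group. The arylacetyl imide offers an acidic CH2 and a well-understood facial bias. The precursor pair has no stereocentre of its own apart from the auxiliary. The forward reaction must deliver the (R) centre without later epimerisation of the acidic α-aryl position.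

**10 to 1, 8 and 11.** The N-acyl bond of 10 is cut to acid 7 and auxiliary 8. The aryl–CH2 bond of 7 is traced through aldehyde 6 and alkene 5 to an allyl group placed by a Claisen rearrangement (4 from 3), which leads via 2 to dihydroconiferyl alcohol 1. The Claisen route is preferred to a direct ortho-functionalisation of 1 because only one ortho position is free, so the regiochemistry is fixed. Bromide 12 comes from the catalogue alcohol 11.

## Roads not taken

**Alternative 1:** flavanone ring contraction. The cut is C3–C3a, formed by a 1,2-shift of the benzo-ring carbon. Flavanone A2 would be treated with PhI(OAc)2 and H2SO4 in trimethyl orthoformate to give the trans ester A1, the former C4 leaving the ring as the ester carbon.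
- Merits: the reaction type is established on flavanones, the trans relationship comes from the migration itself, and C9 arrives at the ester level. On precedent this road is better than the chosen one.
- Weak points: A2 must be enantiopure, and flavanones racemise by reversible retro-oxa-Michael ring opening. The acidic oxidising medium meets a very electron-rich benzo ring and a C2 that ionises easily even with the pivalate in place. After the key step, reduction and depivaloylation leave three hydroxyls to differentiate on the finished, fragile ring.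
- Comparison: the chosen plan sets against it a stereocentre fixed by a robust auxiliary alkylation, all protecting-group work done before the ring exists, and the target obtained directly from the last step.

**Alternative 2:** aryl radical cyclisation with TEMPO capture. The cuts are C3–C3a and C9–O. Iodide A4 with Bu3SnH would give an aryl radical that adds 5-exo to the vinyl group; TEMPO traps the primary radical to give A3.
- Merits: two bonds in one step, convergent union of the rings by an ether bond, and a C9 oxygen that arrives already masked. In convergence it is at least as good as the chosen plan.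
- Weak points: the allylic–benzylic C–O stereocentre of A4 must be made by enantioselective allylic etherification or invertive Mitsunobu coupling, both delicate at so electron-rich a position. The 2,3-relationship is set kinetically, and C3 cannot be corrected afterwards. The ring A benzyl ether must be hydrogenolysed after O1–C2 exists.
- Comparison: the chosen plan offers thermodynamic control of the trans relationship and deprotection before cyclisation.

**Alternative 3:** rhodium carbenoid C–H insertion. The cut is C2–C3. Diazoester A6 on a chiral dirhodium tetracarboxylate such as Rh2(R-PTTL)4 would insert into a benzylic C–H bond of the aryl benzyl ether, giving the cis ester A5.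
- Merits: this is the strongest rival. Absolute configuration is set catalytically, no auxiliary is put on and taken off, and the insertion is known on close relatives. On precedent and catalytic economy it is better than the chosen plan.
- Weak points: A5 needs base-mediated epimerisation at C3, and the ester enolate can also expel the O1 phenoxide and open the ring. The C7 methoxy group flanks the ether oxygen and may disturb the insertion geometry. The endgame again differentiates three hydroxyls and debenzylates ring A on the finished ring.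
- Comparison: the chosen plan has no manipulation of the finished ring system and a last step run on the unprotected sulfate in water. The price is a key step without direct precedent, for which a conventional closure of the same bond is held in reserve.

Key step: step 15

Assumption: the hydrogen sulfates 18, 19 and 21 are drawn in the neutral acid form but would be handled and isolated as their sodium salts, a change of counter-ion only.

Assumption: eugenol oxidase from Rhodococcus jostii RHA1, the member of the vanillyl-alcohol oxidase family whose usual substrates are guaiacols, is taken as the 4-alkylphenol oxidase.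

## Route

Step 1
Reactants: 1 dihydroconiferyl alcohol
Product: 2 3-[3-methoxy-4-(prop-2-enyloxy)phenyl]propan-1-ol
Conditions: allyl bromide, K2CO3, acetone, reflux
Reagents that add atoms: allyl bromide, C=CCBr
Why: Williamson etherification; K2CO3 deprotonates the phenol but not the primary alcohol, so only the phenol is allylated.

Step 2
Reactants: 2 3-[3-methoxy-4-(prop-2-enyloxy)phenyl]propan-1-ol
Product: 3 tert-butyl{3-[3-methoxy-4-(prop-2-enyloxy)phenyl]propoxy}diphenylsilane
Conditions: t-BuPh2SiCl, imidazole, DMF, rt
Reagents that add atoms: tert-butyl(chloro)diphenylsilane, CC(C)(C)[Si](Cl)(c1ccccc1)c1ccccc1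
Why: Standard silylation of a primary alcohol; this silyl ether tolerates the later heat, enolate, hydride and NaH steps and is removed by fluoride without touching benzyl ethers.

Step 3
Reactants: 3 tert-butyl{3-[3-methoxy-4-(prop-2-enyloxy)phenyl]propoxy}diphenylsilane
Product: 4 4-[3-(tert-butyldiphenylsilyloxy)propyl]-2-methoxy-6-(prop-2-enyl)phenol
Conditions: N,N-diethylaniline, 195 °C, argon
Reagents that add atoms: none
Why: Aromatic Claisen rearrangement; one ortho position carries the methoxy group, so the allyl group is delivered to the only free one and tautomerisation restores the phenol.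

Step 4
Reactants: 4 4-[3-(tert-butyldiphenylsilyloxy)propyl]-2-methoxy-6-(prop-2-enyl)phenol
Product: 5 {3-[4-benzyloxy-3-methoxy-5-(prop-2-enyl)phenyl]propoxy}(tert-butyl)diphenylsilane
Conditions: BnBr, K2CO3, DMF, 60 °C
Reagents that add atoms: benzyl bromide, BrCc1ccccc1
Why: Williamson benzylation of the hindered phenol; the benzyl ether shields the ring B phenol from periodate and chlorite and leaves with the other benzyl groups in step 14.

Step 5
Reactants: 5 {3-[4-benzyloxy-3-methoxy-5-(prop-2-enyl)phenyl]propoxy}(tert-butyl)diphenylsilane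
Product: 6 2-{2-benzyloxy-5-[3-(tert-butyldiphenylsilyloxy)propyl]-3-methoxyphenyl}acetaldehyde
Conditions: OsO4 (cat.), NaIO4, 2,6-lutidine, dioxane/H2O, rt; used crude
Reagents that add atoms: sodium periodate, [Na+].[O-]I(=O)(=O)=O (terminal oxidant and oxygen source, passed on through catalytic osmium tetroxide, O=[Os](=O)(=O)=O)
Why: Lemieux–Johnson oxidation: osmium-catalysed dihydroxylation of the terminal alkene and periodate cleavage of the diol in one flask; 2,6-lutidine suppresses side reactions of the sensitive arylacetaldehyde.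

Step 6
Reactants: 6 2-{2-benzyloxy-5-[3-(tert-butyldiphenylsilyloxy)propyl]-3-methoxyphenyl}acetaldehyde
Product: 7 2-{2-benzyloxy-5-[3-(tert-butyldiphenylsilyloxy)propyl]-3-methoxyphenyl}acetic acid
Conditions: NaClO2, NaH2PO4, 2-methyl-2-butene, t-BuOH/H2O, 0 °C to rt
Reagents that add atoms: sodium chlorite, [Na+].[O-]Cl=O
Why: Pinnick oxidation; chlorous acid converts the aldehyde into the acid under buffered conditions, and 2-methyl-2-butene scavenges HOCl so that the electron-rich ring is not chlorinated.

Step 7
Reactants: 7 2-{2-benzyloxy-5-[3-(tert-butyldiphenylsilyloxy)propyl]-3-methoxyphenyl}acetic acid; 8 (4R)-4-benzyl-1,3-oxazolidin-2-one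
Product: 10 (4R)-4-benzyl-3-(2-{2-benzyloxy-5-[3-(tert-butyldiphenylsilyloxy)propyl]-3-methoxyphenyl}acetyl)-1,3-oxazolidin-2-one, via mixed pivalic anhydride 9 (not isolated)
Conditions: Me3CCOCl, Et3N, THF, −20 °C; then 8, LiCl, −20 °C to rt
Reagents that add atoms: pivaloyl chloride, CC(C)(C)C(Cl)=O (its acyl group is carried only in intermediate 9)
Why: N-acylation of the Evans auxiliary through a mixed anhydride; the LiCl/Et3N protocol avoids strong base, and the oxazolidinone attacks the less hindered arylacetyl carbonyl.

Step 8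
Reactants: 11 (4-benzyloxy-3-methoxyphenyl)methanol
Product: 12 1-benzyloxy-4-(bromomethyl)-2-methoxybenzene
Conditions: PBr3, Et2O, 0 °C; used without storage
Reagents that add atoms: phosphorus tribromide, BrP(Br)Br
Why: Conversion of a benzylic alcohol into the bromide by bromide displacement on the phosphite ester.

Step 9
Reactants: 10 (4R)-4-benzyl-3-(2-{2-benzyloxy-5-[3-(tert-butyldiphenylsilyloxy)propyl]-3-methoxyphenyl}acetyl)-1,3-oxazolidin-2-one; 12 1-benzyloxy-4-(bromomethyl)-2-methoxybenzene
Product: 14 (4R)-4-benzyl-3-[(2R)-2-{2-benzyloxy-5-[3-(tert-butyldiphenylsilyloxy)propyl]-3-methoxyphenyl}-3-(4-benzyloxy-3-methoxyphenyl)propanoyl]-1,3-oxazolidin-2-one, via sodium Z-enolate 13 (not isolated)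
Conditions: NaN(SiMe3)2 (0.98 equiv), THF, −78 °C; then 12, −78 to −40 °C
Reagents that add atoms: sodium bis(trimethylsilyl)amide, C[Si](C)(C)[N-][Si](C)(C)C.[Na+] (sodium is carried only in intermediate 13)
Why: Evans asymmetric alkylation: the chelated (Z)-sodium enolate 13 is shielded on one face by the C4 benzyl group of the (R)-auxiliary, so bromide 12 should add to the opposite face and set the (R) centre that becomes C3 of the target; a slight deficit of base guards against proton exchange at the acidic α-aryl position.

Step 10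
Reactants: 14 (4R)-4-benzyl-3-[(2R)-2-{2-benzyloxy-5-[3-(tert-butyldiphenylsilyloxy)propyl]-3-methoxyphenyl}-3-(4-benzyloxy-3-methoxyphenyl)propanoyl]-1,3-oxazolidin-2-one
Product: 15 (2R)-2-{2-benzyloxy-5-[3-(tert-butyldiphenylsilyloxy)propyl]-3-methoxyphenyl}-3-(4-benzyloxy-3-methoxyphenyl)propan-1-ol
Conditions: LiBH4, MeOH (1.1 equiv), Et2O, 0 °C
Reagents that add atoms: none
Why: Reductive cleavage of the N-acyl oxazolidinone with LiBH4 gives the primary alcohol and returns auxiliary 8; the mild hydride should not epimerise the α-aryl centre and leaves silyl and benzyl ethers intact.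

Step 11
Reactants: 15 (2R)-2-{2-benzyloxy-5-[3-(tert-butyldiphenylsilyloxy)propyl]-3-methoxyphenyl}-3-(4-benzyloxy-3-methoxyphenyl)propan-1-ol
Product: 16 {3-[4-benzyloxy-3-[(2R)-1-benzyloxy-3-(4-benzyloxy-3-methoxyphenyl)propan-2-yl]-5-methoxyphenyl]propoxy}(tert-butyl)diphenylsilane
Conditions: NaH, BnBr, Bu4NI (cat.), THF/DMF, 0 °C to rt
Reagents that add atoms: benzyl bromide, BrCc1ccccc1
Why: Williamson benzylation of the primary alkoxide; masking C9–OH ensures that only the chain alcohol is sulfated later, and the group leaves in the same hydrogenolysis as the aryl benzyl ethers.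

Step 12
Reactants: 16 {3-[4-benzyloxy-3-[(2R)-1-benzyloxy-3-(4-benzyloxy-3-methoxyphenyl)propan-2-yl]-5-methoxyphenyl]propoxy}(tert-butyl)diphenylsilane
Product: 17 3-{4-benzyloxy-3-[(2R)-1-benzyloxy-3-(4-benzyloxy-3-methoxyphenyl)propan-2-yl]-5-methoxyphenyl}propan-1-ol
Conditions: Bu4NF, THF, rt
Reagents that add atoms: none
Why: Fluoride cleavage of the silyl ether, driven by the strength of the Si–F bond; benzyl ethers are inert.

Step 13
Reactants: 17 3-{4-benzyloxy-3-[(2R)-1-benzyloxy-3-(4-benzyloxy-3-methoxyphenyl)propan-2-yl]-5-methoxyphenyl}propan-1-ol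
Product: 18 3-{4-benzyloxy-3-[(2R)-1-benzyloxy-3-(4-benzyloxy-3-methoxyphenyl)propan-2-yl]-5-methoxyphenyl}propyl hydrogen sulfate
Conditions: SO3·pyridine, pyridine, rt; NaHCO3 (aq) work-up
Reagents that add atoms: sulfur trioxide pyridine complex, O=S(=O)=O.c1ccncc1
Why: O-sulfation of the only free hydroxyl with the sulfur trioxide–pyridine complex; bicarbonate work-up gives the stable sodium alkyl sulfate.

Step 14
Reactants: 18 3-{4-benzyloxy-3-[(2R)-1-benzyloxy-3-(4-benzyloxy-3-methoxyphenyl)propan-2-yl]-5-methoxyphenyl}propyl hydrogen sulfate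
Product: 19 3-{4-hydroxy-3-[(2R)-1-hydroxy-3-(4-hydroxy-3-methoxyphenyl)propan-2-yl]-5-methoxyphenyl}propyl hydrogen sulfate
Conditions: H2 (1 atm), Pd(OH)2/C, MeOH/THF, NaHCO3 (trace), rt
Reagents that add atoms: none
Why: Catalytic hydrogenolysis of two aryl benzyl ethers and one alkyl benzyl ether; at this stage the molecule has no benzylic C–O bond of its own and sulfate monoesters are inert to H2 over palladium, so only the protecting groups should be lost.

Step 15
Reactants: 19 3-{4-hydroxy-3-[(2R)-1-hydroxy-3-(4-hydroxy-3-methoxyphenyl)propan-2-yl]-5-methoxyphenyl}propyl hydrogen sulfate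
Product: 21 3-[(2S,3R)-2-(4-hydroxy-3-methoxyphenyl)-3-(hydroxymethyl)-7-methoxy-2,3-dihydro-1-benzofuran-5-yl]propyl hydrogen sulfate, via para-quinone methide 20 (not isolated)
Conditions: eugenol oxidase (Rhodococcus jostii RHA1, flavin adenine dinucleotide enzyme, cat.), catalase, air, KH2PO4/K2HPO4 buffer (50 mM, pH 7.5), 5% DMSO, 25 °C; ultrafiltration, C18 reversed phase
Reagents that add atoms: none
Why: Proposed new method: ring A of 19 is the 4-alkyl-2-methoxyphenol head group that eugenol oxidase normally binds as its phenolate, so hydride transfer from the para-benzylic C2–H to the flavin should give para-quinone methide 20 while O2 reoxidises the reduced flavin to H2O2, which catalase removes; the closest known reaction type is the dehydrogenation of 4-alkylphenols by vanillyl-alcohol oxidase and eugenol oxidase to quinone methides that are then captured by water or lose a proton, capture by an internal phenol being without precedent. The ring B phenol, five atoms from the methide carbon, should then add in a 5-exo-trig oxa-1,6-conjugate addition that forms O1–C2, closes the dihydrofuran and restores the aromaticity of ring A. The new C2 centre is controlled by the preset C3 centre: the aryl group should take the face trans to the C3 hydroxymethyl group (2S,3R), and because 21 keeps the free para-phenol a cis isomer can reopen to 20 and reclose, so trans is also the thermodynamic outcome. The step needs site selectivity between two 4-alkylphenols; this should come from the unhindered guaiacyl ring A fitting the phenolate pocket, whereas ring B carries two ortho substituents, one of them a branched carbon, and an anionic sulfate on its chain. It also needs the phenol to win over water capture and over loss of the C3 proton, which rests on the intramolecular five-membered delivery of the nucleophile. No protecting group is required in buffer, and the sulfate makes the substrate water soluble.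

## Compound list

1 | dihydroconiferyl alcohol, 4-(3-hydroxypropyl)-2-methoxyphenol | COc1cc(CCCO)ccc1O | starting material
2 | 3-[3-methoxy-4-(prop-2-enyloxy)phenyl]propan-1-ol | COc1cc(CCCO)ccc1OCC=C | intermediate
3 | tert-butyl{3-[3-methoxy-4-(prop-2-enyloxy)phenyl]propoxy}diphenylsilane | COc1cc(CCCO[Si](c2ccccc2)(c2ccccc2)C(C)(C)C)ccc1OCC=C | intermediate
4 | 4-[3-(tert-butyldiphenylsilyloxy)propyl]-2-methoxy-6-(prop-2-enyl)phenol | COc1cc(CCCO[Si](c2ccccc2)(c2ccccc2)C(C)(C)C)cc(CC=C)c1O | intermediate
5 | {3-[4-benzyloxy-3-methoxy-5-(prop-2-enyl)phenyl]propoxy}(tert-butyl)diphenylsilane | COc1cc(CCCO[Si](c2ccccc2)(c2ccccc2)C(C)(C)C)cc(CC=C)c1OCc1ccccc1 | intermediate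
6 | 2-{2-benzyloxy-5-[3-(tert-butyldiphenylsilyloxy)propyl]-3-methoxyphenyl}acetaldehyde | COc1cc(CCCO[Si](c2ccccc2)(c2ccccc2)C(C)(C)C)cc(CC=O)c1OCc1ccccc1 | intermediate
7 | 2-{2-benzyloxy-5-[3-(tert-butyldiphenylsilyloxy)propyl]-3-methoxyphenyl}acetic acid | COc1cc(CCCO[Si](c2ccccc2)(c2ccccc2)C(C)(C)C)cc(CC(=O)O)c1OCc1ccccc1 | intermediate
8 | (4R)-4-benzyl-1,3-oxazolidin-2-one | O=C1N[C@H](Cc2ccccc2)CO1 | starting material
9 | 2-{2-benzyloxy-5-[3-(tert-butyldiphenylsilyloxy)propyl]-3-methoxyphenyl}acetic pivalic anhydride | COc1cc(CCCO[Si](c2ccccc2)(c2ccccc2)C(C)(C)C)cc(CC(=O)OC(=O)C(C)(C)C)c1OCc1ccccc1 | intermediate (not isolated)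
10 | (4R)-4-benzyl-3-(2-{2-benzyloxy-5-[3-(tert-butyldiphenylsilyloxy)propyl]-3-methoxyphenyl}acetyl)-1,3-oxazolidin-2-one | COc1cc(CCCO[Si](c2ccccc2)(c2ccccc2)C(C)(C)C)cc(CC(=O)N2[C@H](Cc3ccccc3)COC2=O)c1OCc1ccccc1 | intermediate
11 | (4-benzyloxy-3-methoxyphenyl)methanol | COc1cc(CO)ccc1OCc1ccccc1 | starting material
12 | 1-benzyloxy-4-(bromomethyl)-2-methoxybenzene | COc1cc(CBr)ccc1OCc1ccccc1 | intermediate
13 | sodium (Z)-enolate of imide 10 | COc1cc(CCCO[Si](c2ccccc2)(c2ccccc2)C(C)(C)C)cc(/C=C(\[O-])N2[C@H](Cc3ccccc3)COC2=O)c1OCc1ccccc1.[Na+] | intermediate (not isolated)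
14 | (4R)-4-benzyl-3-[(2R)-2-{2-benzyloxy-5-[3-(tert-butyldiphenylsilyloxy)propyl]-3-methoxyphenyl}-3-(4-benzyloxy-3-methoxyphenyl)propanoyl]-1,3-oxazolidin-2-one | COc1cc(C[C@@H](C(=O)N2[C@H](Cc3ccccc3)COC2=O)c2cc(CCCO[Si](c3ccccc3)(c3ccccc3)C(C)(C)C)cc(OC)c2OCc2ccccc2)ccc1OCc1ccccc1 | intermediate
15 | (2R)-2-{2-benzyloxy-5-[3-(tert-butyldiphenylsilyloxy)propyl]-3-methoxyphenyl}-3-(4-benzyloxy-3-methoxyphenyl)propan-1-ol | COc1cc(C[C@@H](CO)c2cc(CCCO[Si](c3ccccc3)(c3ccccc3)C(C)(C)C)cc(OC)c2OCc2ccccc2)ccc1OCc1ccccc1 | intermediate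
16 | {3-[4-benzyloxy-3-[(2R)-1-benzyloxy-3-(4-benzyloxy-3-methoxyphenyl)propan-2-yl]-5-methoxyphenyl]propoxy}(tert-butyl)diphenylsilane | COc1cc(C[C@@H](COCc2ccccc2)c2cc(CCCO[Si](c3ccccc3)(c3ccccc3)C(C)(C)C)cc(OC)c2OCc2ccccc2)ccc1OCc1ccccc1 | intermediate
17 | 3-{4-benzyloxy-3-[(2R)-1-benzyloxy-3-(4-benzyloxy-3-methoxyphenyl)propan-2-yl]-5-methoxyphenyl}propan-1-ol | COc1cc(C[C@@H](COCc2ccccc2)c2cc(CCCO)cc(OC)c2OCc2ccccc2)ccc1OCc1ccccc1 | intermediate
18 | 3-{4-benzyloxy-3-[(2R)-1-benzyloxy-3-(4-benzyloxy-3-methoxyphenyl)propan-2-yl]-5-methoxyphenyl}propyl hydrogen sulfate | COc1cc(C[C@@H](COCc2ccccc2)c2cc(CCCOS(=O)(=O)O)cc(OC)c2OCc2ccccc2)ccc1OCc1ccccc1 | intermediate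
19 | 3-{4-hydroxy-3-[(2R)-1-hydroxy-3-(4-hydroxy-3-methoxyphenyl)propan-2-yl]-5-methoxyphenyl}propyl hydrogen sulfate | COc1cc(C[C@@H](CO)c2cc(CCCOS(=O)(=O)O)cc(OC)c2O)ccc1O | intermediate
20 | 3-{4-hydroxy-3-[(2R)-1-hydroxy-3-(3-methoxy-4-oxocyclohexa-2,5-dien-1-ylidene)propan-2-yl]-5-methoxyphenyl}propyl hydrogen sulfate (para-quinone methide) | COC1=CC(=C[C@@H](CO)c2cc(CCCOS(=O)(=O)O)cc(OC)c2O)C=CC1=O | intermediate (not isolated)
21 | 3-[(2S,3R)-2-(4-hydroxy-3-methoxyphenyl)-3-(hydroxymethyl)-7-methoxy-2,3-dihydro-1-benzofuran-5-yl]propyl hydrogen sulfate | COc1cc([C@H]2Oc3c(OC)cc(CCCOS(=O)(=O)O)cc3[C@@H]2CO)ccc1O | target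

## Step count and risks

Total: 15 steps. Longest linear sequence: 14 steps (steps 1–7 and 9–15, from 1); step 8 is a one-step side branch.

**Step 15 (key step, the one step that carries the new-method label).** Four things may go wrong:
- no productive binding, because the substituent on the benzylic carbon is branched and arylated, far larger than the chains this enzyme family normally accepts;
- loss of the C3 proton from enzyme-bound 20, the usual fate of quinone methides from longer 4-alkylphenols in this family, which would give a stilbene and erase C3;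
- capture of 20 by water instead of by the ring B phenol;
- slow competing oxidation at ring B.

Fallback with known chemistry: the same O1–C2 bond is closed by ionising a benzylic alcohol instead of by dehydrogenation. It sets out from acid 7 and returns at target 21.
- Acid 7 is coupled (Me3CCOCl, Et3N, LiCl) with commercial (4S)-4-benzyl-1,3-oxazolidin-2-one (O=C1N[C@@H](Cc2ccccc2)CO1) to give the enantiomeric imide F1. The enantiomeric auxiliary is needed because a boron enolate reacts on the face opposite to that of the chelated sodium enolate of step 9.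
- An Evans syn aldol reaction (Bu2BOTf, i-Pr2NEt, CH2Cl2, −78 to 0 °C) with commercial 4-benzyloxy-3-methoxybenzaldehyde (COc1cc(C=O)ccc1OCc1ccccc1) should give the syn aldol adduct F2, in which the ring B-bearing carbon has the same spatial arrangement as in 15.
- LiBH4 reduction gives the 1,3-diol F3.
- Hydrogenolysis of the two aryl benzyl ethers (H2, Pd/C, EtOAc, trace Et3N) gives the bis-phenol F4.
- Catalytic p-TsOH in CH2Cl2 ionises the benzylic alcohol para to the ring A phenol, and the ring B phenol closes to the trans-dihydrobenzofuran F5. This is thermodynamic control; the carbinol configuration of the aldol is lost.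
- Ac2O/pyridine gives the diacetate F6, HF·pyridine removes the silyl group to give the primary alcohol F7, and SO3·pyridine gives the sulfate F8.
- K2CO3 in MeOH removes both acetates and delivers 21.

**Step 9 (auxiliary alkylation).** The diastereomeric purity may erode by proton exchange between enolate 13 and the product, whose α-hydrogen is activated by the imide and by ring B. The enolate may also fragment to a ketene on warming, and the electron-rich bromide 12 may decompose. Fallback, from acid 7 to alcohol 15:
- Perkin condensation of 7 with 4-benzyloxy-3-methoxybenzaldehyde (Ac2O, Et3N, 110 °C) gives the (E)-2,3-diarylacrylic acid F9.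
- Asymmetric hydrogenation with a chiral ruthenium bisphosphine catalyst such as Ru(OAc)2(BINAP), the ligand enantiomer chosen to deliver the (R) centre, gives the (2R)-diarylpropanoic acid F10.
- BH3·SMe2 reduces F10 to 15.

**Step 14 (hydrogenolysis on the sulfate).** Cleavage of the aliphatic benzyl ether may stall on the anionic, poorly soluble substrate after the two aryl benzyl ethers have gone. Fallback, from alcohol 15 to 19:
- Acetylation (Ac2O, pyridine, DMAP) gives the acetate F11.
- HF·pyridine gives the chain alcohol F12.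
- SO3·pyridine gives the sulfate F13.
- Hydrogenolysis now only has to remove the two aryl benzyl ethers, giving the bis-phenol acetate F14.
- K2CO3 in MeOH removes the acetate and gives 19.

**Step 5 (with step 6; the arylacetaldehyde).** Aldehyde 6 enolises readily and may self-condense or be degraded by further oxidative cleavage before it is oxidised. Fallback, from alkene 5 to acid 7:
- Ozonolysis in methanolic NaOH/CH2Cl2 at −78 °C traps the transient aldehyde as its hemiacetal and oxidises it in the same flask to the methyl ester F15.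
- LiOH in THF/H2O gives 7.

## Further compounds

F1 | step 15 | (4S)-4-benzyl-3-(2-{2-benzyloxy-5-[3-(tert-butyldiphenylsilyloxy)propyl]-3-methoxyphenyl}acetyl)-1,3-oxazolidin-2-one | COc1cc(CCCO[Si](c2ccccc2)(c2ccccc2)C(C)(C)C)cc(CC(=O)N2[C@@H](Cc3ccccc3)COC2=O)c1OCc1ccccc1
F2 | step 15 | (4S)-4-benzyl-3-[(2S,3S)-2-{2-benzyloxy-5-[3-(tert-butyldiphenylsilyloxy)propyl]-3-methoxyphenyl}-3-(4-benzyloxy-3-methoxyphenyl)-3-hydroxypropanoyl]-1,3-oxazolidin-2-one | COc1cc([C@@H](O)[C@@H](C(=O)N2[C@@H](Cc3ccccc3)COC2=O)c2cc(CCCO[Si](c3ccccc3)(c3ccccc3)C(C)(C)C)cc(OC)c2OCc2ccccc2)ccc1OCc1ccccc1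
F3 | step 15 | (1S,2R)-1-(4-benzyloxy-3-methoxyphenyl)-2-{2-benzyloxy-5-[3-(tert-butyldiphenylsilyloxy)propyl]-3-methoxyphenyl}propane-1,3-diol | COc1cc([C@@H](O)[C@@H](CO)c2cc(CCCO[Si](c3ccccc3)(c3ccccc3)C(C)(C)C)cc(OC)c2OCc2ccccc2)ccc1OCc1ccccc1
F4 | step 15 | (1S,2R)-2-{5-[3-(tert-butyldiphenylsilyloxy)propyl]-2-hydroxy-3-methoxyphenyl}-1-(4-hydroxy-3-methoxyphenyl)propane-1,3-diol | COc1cc([C@@H](O)[C@@H](CO)c2cc(CCCO[Si](c3ccccc3)(c3ccccc3)C(C)(C)C)cc(OC)c2O)ccc1O
F5 | step 15 | 4-[(2S,3R)-5-[3-(tert-butyldiphenylsilyloxy)propyl]-3-(hydroxymethyl)-7-methoxy-2,3-dihydro-1-benzofuran-2-yl]-2-methoxyphenol | COc1cc([C@H]2Oc3c(OC)cc(CCCO[Si](c4ccccc4)(c4ccccc4)C(C)(C)C)cc3[C@@H]2CO)ccc1O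
F6 | step 15 | [(2S,3R)-2-(4-acetoxy-3-methoxyphenyl)-5-[3-(tert-butyldiphenylsilyloxy)propyl]-7-methoxy-2,3-dihydro-1-benzofuran-3-yl]methyl acetate | COc1cc([C@H]2Oc3c(OC)cc(CCCO[Si](c4ccccc4)(c4ccccc4)C(C)(C)C)cc3[C@@H]2COC(C)=O)ccc1OC(C)=O
F7 | step 15 | [(2S,3R)-2-(4-acetoxy-3-methoxyphenyl)-5-(3-hydroxypropyl)-7-methoxy-2,3-dihydro-1-benzofuran-3-yl]methyl acetate | COc1cc([C@H]2Oc3c(OC)cc(CCCO)cc3[C@@H]2COC(C)=O)ccc1OC(C)=O
F8 | step 15 | 3-[(2S,3R)-3-(acetoxymethyl)-2-(4-acetoxy-3-methoxyphenyl)-7-methoxy-2,3-dihydro-1-benzofuran-5-yl]propyl hydrogen sulfate | COc1cc([C@H]2Oc3c(OC)cc(CCCOS(=O)(=O)O)cc3[C@@H]2COC(C)=O)ccc1OC(C)=O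
F9 | step 9 | (E)-2-{2-benzyloxy-5-[3-(tert-butyldiphenylsilyloxy)propyl]-3-methoxyphenyl}-3-(4-benzyloxy-3-methoxyphenyl)prop-2-enoic acid | COc1cc(/C=C(\c2cc(CCCO[Si](c3ccccc3)(c3ccccc3)C(C)(C)C)cc(OC)c2OCc2ccccc2)C(=O)O)ccc1OCc1ccccc1
F10 | step 9 | (2R)-2-{2-benzyloxy-5-[3-(tert-butyldiphenylsilyloxy)propyl]-3-methoxyphenyl}-3-(4-benzyloxy-3-methoxyphenyl)propanoic acid | COc1cc(C[C@@H](C(=O)O)c2cc(CCCO[Si](c3ccccc3)(c3ccccc3)C(C)(C)C)cc(OC)c2OCc2ccccc2)ccc1OCc1ccccc1
F11 | step 14 | (2R)-2-{2-benzyloxy-5-[3-(tert-butyldiphenylsilyloxy)propyl]-3-methoxyphenyl}-3-(4-benzyloxy-3-methoxyphenyl)propyl acetate | COc1cc(C[C@@H](COC(C)=O)c2cc(CCCO[Si](c3ccccc3)(c3ccccc3)C(C)(C)C)cc(OC)c2OCc2ccccc2)ccc1OCc1ccccc1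
F12 | step 14 | (2R)-2-[2-benzyloxy-5-(3-hydroxypropyl)-3-methoxyphenyl]-3-(4-benzyloxy-3-methoxyphenyl)propyl acetate | COc1cc(C[C@@H](COC(C)=O)c2cc(CCCO)cc(OC)c2OCc2ccccc2)ccc1OCc1ccccc1
F13 | step 14 | (2R)-2-{2-benzyloxy-3-methoxy-5-[3-(sulfooxy)propyl]phenyl}-3-(4-benzyloxy-3-methoxyphenyl)propyl acetate | COc1cc(C[C@@H](COC(C)=O)c2cc(CCCOS(=O)(=O)O)cc(OC)c2OCc2ccccc2)ccc1OCc1ccccc1
F14 | step 14 | (2R)-2-{2-hydroxy-3-methoxy-5-[3-(sulfooxy)propyl]phenyl}-3-(4-hydroxy-3-methoxyphenyl)propyl acetate | COc1cc(C[C@@H](COC(C)=O)c2cc(CCCOS(=O)(=O)O)cc(OC)c2O)ccc1O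
F15 | step 5 | methyl 2-{2-benzyloxy-5-[3-(tert-butyldiphenylsilyloxy)propyl]-3-methoxyphenyl}acetate | COc1cc(CCCO[Si](c2ccccc2)(c2ccccc2)C(C)(C)C)cc(CC(=O)OC)c1OCc1ccccc1
A1 | alternative 1 | methyl (2S,3S)-5-[3-(tert-butyldiphenylsilyloxy)propyl]-7-methoxy-2-[3-methoxy-4-(pivaloyloxy)phenyl]-2,3-dihydro-1-benzofuran-3-carboxylate (trans) | COc1cc([C@H]2Oc3c(OC)cc(CCCO[Si](c4ccccc4)(c4ccccc4)C(C)(C)C)cc3[C@@H]2C(=O)OC)ccc1OC(=O)C(C)(C)C
A2 | alternative 1 | (2S)-6-[3-(tert-butyldiphenylsilyloxy)propyl]-8-methoxy-2-[3-methoxy-4-(pivaloyloxy)phenyl]chroman-4-one | COc1cc([C@H]2Oc3c(OC)cc(CCCO[Si](c4ccccc4)(c4ccccc4)C(C)(C)C)cc3C(=O)C2)ccc1OC(=O)C(C)(C)C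
A3 | alternative 2 | (2S,3R)-2-(4-benzyloxy-3-methoxyphenyl)-5-[3-(tert-butyldimethylsilyloxy)propyl]-7-methoxy-3-[(2,2,6,6-tetramethylpiperidin-1-yl)oxymethyl]-2,3-dihydro-1-benzofuran | COc1cc([C@H]2Oc3c(OC)cc(CCCO[Si](C)(C)C(C)(C)C)cc3[C@@H]2CON2C(C)(C)CCCC2(C)C)ccc1OCc1ccccc1
A4 | alternative 2 | (3-{4-[(1S)-1-(4-benzyloxy-3-methoxyphenyl)prop-2-enyloxy]-3-iodo-5-methoxyphenyl}propoxy)(tert-butyl)dimethylsilane | COc1cc([C@H](C=C)Oc2c(I)cc(CCCO[Si](C)(C)C(C)(C)C)cc2OC)ccc1OCc1ccccc1
A5 | alternative 3 | methyl (2S,3R)-2-(4-benzyloxy-3-methoxyphenyl)-5-[3-(tert-butyldimethylsilyloxy)propyl]-7-methoxy-2,3-dihydro-1-benzofuran-3-carboxylate (cis) | COc1cc([C@H]2Oc3c(OC)cc(CCCO[Si](C)(C)C(C)(C)C)cc3[C@H]2C(=O)OC)ccc1OCc1ccccc1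
A6 | alternative 3 | methyl 2-{2-[(4-benzyloxy-3-methoxyphenyl)methoxy]-5-[3-(tert-butyldimethylsilyloxy)propyl]-3-methoxyphenyl}-2-diazoacetate | COc1cc(COc2c(OC)cc(CCCO[Si](C)(C)C(C)(C)C)cc2C(=[N+]=[N-])C(=O)OC)ccc1OCc1ccccc1
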